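**Remark (one assumption on the chemistry):** atoms are named by germacrane numbering (ring C1–C10, lactone O–C6/C7/C11/C12, exocyclic CH2 = C13, ester on C8–O; target = 3S,6R,7R,8R,10S,4Z). The macrocyclisation is assumed to follow the closed chair transition state (anti, 8S carbinol), which is why C8 is inverted in the esterification step.

## Retrosynthetic overview

1. Target ⇐ desilylation and Mitsunobu esterification (inversion at C8) of the ten-membered 8-epi alcohol.
2. 8-epi alcohol ⇐ ring bond C7–C8: intramolecular Nozaki–Hiyama allylation of a C8 aldehyde by a 3-(bromomethyl)butenolide. Feature used: the exocyclic C13=C11 of the γ-lactone ring is homoallylic to the C8 oxygen across the ring bond C7–C8 (C13=C11–C7–C8–O), so methylene lactone plus C8 carbinol is the SE2′ retron of a butenolide with endocyclic C7=C11 and CH2Br at C13.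
3. Seco chain ⇐ bond C3–C4: Ni/Cr coupling of a (Z)-vinyl iodide butenolide (C4–C7, C11–C13) with an aldehyde (C1–C3, C8–C10); C3 is then set by CBS reduction.
4. Vinyl iodide ⇐ crotonaldehyde + propynyl Grignard (Sharpless kinetic resolution sets C6, Red-Al/I2 sets Z-C4=C5, RCM closes the butenolide). Aldehyde ⇐ geraniol (Sharpless epoxidation sets C10).
5. Ring order: butenolide (γ-lactone ring) first, ten-membered carbocycle last; the 1,3-dioxane carried in between is a temporary protecting ring.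

Key step: step 19

## Route

Step 1
Reactants: 1 2-(bromomethyl)acrylic acid; 2 4-methoxybenzyl alcohol
Product: 3 2-{[(4-methoxybenzyl)oxy]methyl}acrylic acid
Conditions: NaH (2.2 equiv), THF, 0 °C to rt; aq. HCl work-up
Reagents that add atoms: none
Why: Williamson-type allylic substitution (SN2 and SN2′ are degenerate here) of bromide by the PMB alkoxide on the carboxylate salt; no stereocentre is involved.

Step 2
Reactants: 4 (E)-crotonaldehyde; 5 1-propynylmagnesium bromide
Product: 6 rac-(E)-hept-2-en-5-yn-4-ol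
Conditions: THF, −78 to 0 °C; aq. work-up
Reagents that add atoms: none
Why: Grignard 1,2-addition of an alkynylmagnesium halide to an enal, giving the racemic carbinol that becomes C6.

Step 3
Reactants: 6 rac-(E)-hept-2-en-5-yn-4-ol
Product: 7 (4S,2E)-hept-2-en-5-yn-4-ol (recovered enantiomer)
Conditions: Ti(OiPr)4, L-(+)-DIPT, t-BuOOH (0.6 equiv), 4 Å MS, CH2Cl2, −20 °C
Reagents that add atoms: none
Why: Sharpless kinetic resolution of a secondary E-allylic alcohol; with L-(+)-tartrate the (R)-enantiomer should be epoxidised fast (erythro epoxy alcohol), and the (S)-alcohol, whose alkynyl group would have to point into the tartrate ligand, is recovered.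

Step 4
Reactants: 7 (4S,2E)-hept-2-en-5-yn-4-ol
Product: 9 (2E,4S,5Z)-6-iodohepta-2,5-dien-4-ol, via cyclic vinylalanate 8 (not isolated)
Conditions: Red-Al, THF, 0 °C to rt; EtOAc quench; then I2, THF, −78 to 0 °C
Reagents that add atoms: iodine, II
Why: hydroxyl-directed trans-hydroalumination of the propargylic alcohol puts Al on the distal methyl-bearing carbon in a five-membered alanate, and iodinolysis with retention gives the (Z)-vinyl iodide (I cis to the carbinol carbon), which fixes the C4=C5 geometry; the propenyl group is inert.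

Step 5
Reactants: 9 (2E,4S,5Z)-6-iodohepta-2,5-dien-4-ol; 3 2-{[(4-methoxybenzyl)oxy]methyl}acrylic acid
Product: 10 (2E,4S,5Z)-6-iodohepta-2,5-dien-4-yl 2-{[(4-methoxybenzyl)oxy]methyl}acrylate
Conditions: DCC, DMAP (cat.), CH2Cl2, 0 °C to rt
Reagents that add atoms: none
Why: Steglich esterification under near-neutral conditions; the carbinol centre is not touched.

Step 6
Reactants: 10 (2E,4S,5Z)-6-iodohepta-2,5-dien-4-yl 2-{[(4-methoxybenzyl)oxy]methyl}acrylate
Product: 11 (5S)-5-[(1Z)-2-iodoprop-1-en-1-yl]-3-{[(4-methoxybenzyl)oxy]methyl}furan-2(5H)-one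
Conditions: Hoveyda–Grubbs II (5 mol%), toluene, 80 °C
Reagents that add atoms: none
Why: ring-closing metathesis between the propenyl group and the 1,1-disubstituted acrylate closes the five-membered butenolide with loss of propene; the trisubstituted iodoalkene is too hindered to enter the cycle.

Step 7
Reactants: 12 geraniol
Product: 13 (2S,3S)-2,3-epoxygeraniol
Conditions: Ti(OiPr)4 (cat.), L-(+)-DET (cat.), t-BuOOH, 4 Å MS, CH2Cl2, −20 °C
Reagents that add atoms: tert-butyl hydroperoxide, CC(C)(C)OO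
Why: Sharpless asymmetric epoxidation; L-(+)-tartrate gives the (2S,3S)-epoxide, whose tertiary C–O centre becomes C10 (S).

Step 8
Reactants: 13 (2S,3S)-2,3-epoxygeraniol
Product: 14 (3S)-3,7-dimethyloct-6-ene-1,3-diol
Conditions: Red-Al, THF, 0 °C
Reagents that add atoms: none
Why: Red-Al opens 2,3-epoxy alcohols by intramolecular hydride delivery at C2 to give the 1,3-diol; the tertiary C–O bond is not broken, so the configuration is kept.

Step 9
Reactants: 14 (3S)-3,7-dimethyloct-6-ene-1,3-diol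
Product: 15 (4S)-2,2,4-trimethyl-4-(4-methylpent-3-en-1-yl)-1,3-dioxane
Conditions: 2,2-dimethoxypropane, PPTS (cat.), CH2Cl2, rt
Reagents that add atoms: 2,2-dimethoxypropane, COC(C)(C)OC
Why: transacetalisation of the 1,3-diol to the acetonide; one group masks C8–OH and C10–OH.

Step 10
Reactants: 15 (4S)-2,2,4-trimethyl-4-(4-methylpent-3-en-1-yl)-1,3-dioxane
Product: 17 3-[(4S)-2,2,4-trimethyl-1,3-dioxan-4-yl]propanal, via secondary ozonide 16 (not isolated)
Conditions: O3, CH2Cl2, −78 °C; then PPh3, −78 °C to rt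
Reagents that add atoms: ozone, [O-][O+]=O
Why: ozonolysis of the only C=C with reductive work-up gives the C3 aldehyde.

Step 11
Reactants: 11 (5S)-5-[(1Z)-2-iodoprop-1-en-1-yl]-3-{[(4-methoxybenzyl)oxy]methyl}furan-2(5H)-one; 17 3-[(4S)-2,2,4-trimethyl-1,3-dioxan-4-yl]propanal
Product: 19 (5R)-5-{(1Z)-3-hydroxy-2-methyl-5-[(4S)-2,2,4-trimethyl-1,3-dioxan-4-yl]pent-1-en-1-yl}-3-{[(4-methoxybenzyl)oxy]methyl}furan-2(5H)-one (both C3 epimers), via alkenylchromium(III) species 18 (not isolated)
Conditions: CrCl2 (4 equiv), NiCl2 (2 mol%), DMSO/THF, rt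
Reagents that add atoms: none
Why: Nozaki–Hiyama–Kishi Ni/Cr coupling of a vinyl iodide with an aldehyde, with retention of the Z geometry and tolerance of lactone, PMB ether and acetal; C3 is formed without useful control and both epimers are carried on.

Step 12
Reactants: 19 C3-epimeric allylic alcohols
Product: 20 (5R)-5-{(1Z)-2-methyl-3-oxo-5-[(4S)-2,2,4-trimethyl-1,3-dioxan-4-yl]pent-1-en-1-yl}-3-{[(4-methoxybenzyl)oxy]methyl}furan-2(5H)-one
Conditions: Dess–Martin periodinane, NaHCO3, CH2Cl2, 0 °C to rt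
Reagents that add atoms: none
Why: Dess–Martin oxidation under buffered, non-basic conditions converges both epimers to the Z-enone without touching the base-sensitive butenolide C6–H.

Step 13
Reactants: 20 Z-enone
Product: 21 (5R)-5-{(1Z,3S)-3-hydroxy-2-methyl-5-[(4S)-2,2,4-trimethyl-1,3-dioxan-4-yl]pent-1-en-1-yl}-3-{[(4-methoxybenzyl)oxy]methyl}furan-2(5H)-one
Conditions: (R)-Me-CBS (0.5 equiv), catecholborane, toluene, −78 °C
Reagents that add atoms: none
Why: Corey–Bakshi–Shibata reduction; the (R)-oxazaborolidine binds the ketone with the α-branched alkenyl group as the large and C2H2 as the small substituent, so hydride delivery should give the (3S)-allylic alcohol by reagent control.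

Step 14
Reactants: 21 (3S)-allylic alcohol
Product: 22 (5R)-5-{(1Z,3S)-3-[(tert-butyldimethylsilyl)oxy]-2-methyl-5-[(4S)-2,2,4-trimethyl-1,3-dioxan-4-yl]pent-1-en-1-yl}-3-{[(4-methoxybenzyl)oxy]methyl}furan-2(5H)-one
Conditions: TBSCl, imidazole, DMF, rt
Reagents that add atoms: tert-butyldimethylsilyl chloride, CC(C)(C)[Si](C)(C)Cl
Why: silylation of the secondary allylic alcohol; imidazole is too weak a base to deprotonate the butenolide γ-position.

Step 15
Reactants: 22 PMB ether
Product: 23 (5R)-5-{(1Z,3S)-3-[(tert-butyldimethylsilyl)oxy]-2-methyl-5-[(4S)-2,2,4-trimethyl-1,3-dioxan-4-yl]pent-1-en-1-yl}-3-(hydroxymethyl)furan-2(5H)-one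
Conditions: DDQ, CH2Cl2/pH 7 buffer, 0 °C to rt
Reagents that add atoms: none
Why: oxidative cleavage of the PMB ether by DDQ; silyl ether, acetonide and butenolide are inert.

Step 16
Reactants: 23 primary allylic alcohol
Product: 24 (5R)-3-(bromomethyl)-5-{(1Z,3S)-3-[(tert-butyldimethylsilyl)oxy]-2-methyl-5-[(4S)-2,2,4-trimethyl-1,3-dioxan-4-yl]pent-1-en-1-yl}furan-2(5H)-one
Conditions: CBr4, PPh3, CH2Cl2, 0 °C
Reagents that add atoms: carbon tetrabromide, BrC(Br)(Br)Br
Why: Appel bromination of the primary allylic alcohol under neutral conditions.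

Step 17
Reactants: 24 bromide acetonide
Product: 25 (5R)-3-(bromomethyl)-5-[(1Z,3S,6S)-3-[(tert-butyldimethylsilyl)oxy]-6,8-dihydroxy-2,6-dimethyloct-1-en-1-yl]furan-2(5H)-one
Conditions: AcOH/THF/H2O (3:1:1), rt
Reagents that add atoms: none
Why: acid hydrolysis of the strained 4,4-disubstituted dioxane acetonide; the secondary TBS ether and the primary allylic bromide should survive at room temperature.

Step 18
Reactants: 25 diol
Product: 26 (5R)-3-(bromomethyl)-5-[(1Z,3S,6S)-3-[(tert-butyldimethylsilyl)oxy]-6-hydroxy-2,6-dimethyl-8-oxooct-1-en-1-yl]furan-2(5H)-one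
Conditions: Dess–Martin periodinane, NaHCO3, CH2Cl2, 0 °C
Reagents that add atoms: none
Why: Dess–Martin oxidation of the primary alcohol to the C8 aldehyde; the tertiary C10–OH cannot be oxidised, and the β-hydroxy aldehyde is used at once.

Step 19
Reactants: 26 seco aldehyde with 3-(bromomethyl)butenolide
Product: 28 (3aR,4S,6S,9S,10Z,11aR)-9-[(tert-butyldimethylsilyl)oxy]-4,6-dihydroxy-6,10-dimethyl-3-methylidene-3a,4,5,6,7,8,9,11a-octahydrocyclodeca[b]furan-2(3H)-one (germacrane numbering 3S,6R,7R,8S,10S), via allylchromium(III) species 27 (not isolated)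
Conditions: CrCl2 (8 equiv), THF/DMF, rt, slow addition (syringe pump) to 2 mM; aq. work-up
Reagents that add atoms: none
Why: Two Cr(II) reduce the allylic C13–Br bond to the allylchromium(III) species 27, which adds through its γ-carbon C7 (the β-carbon of the butenolide) to the C8 aldehyde in a closed six-membered chair transition state (Cr–C13–C11=C7···C8=O), so that C7–C8 forms, the C7=C11 bond moves to the exocyclic C11=C13 position and the butenolide becomes the α-methylene-γ-butyrolactone. The closest known reactions are the Nozaki–Hiyama (Cr) and Zn/In Barbier allylations of aldehydes with 3-(bromomethyl)furan-2(5H)-ones and the Cr(II)-mediated macrocyclisations of ω-formyl 2-(bromomethyl)acrylates to ten-membered carbocycles. The ten-membered carbocycle is closed by a 10-exo-trig addition to the C8 carbonyl (SE2′ at the allyl unit); no other ring is formed, the lactone ring being present before. C7 is controlled by the existing C6 centre, because C8 should bond to the butenolide face opposite the C5 substituent and so give the trans-fused (6R,7R) lactone, the normal low-strain fusion on a ten-membered ring; C8 is controlled by the ring-locked allyl geometry (C6 trans to C13), which with the aldehyde chain equatorial in the chair should give the anti (7R,8S) carbinol. The step needs γ- over α-attack (ten- versus twelve-membered ring), secured by the cyclic transition state of allylchromium reagents; cyclisation over oligomerisation, secured by slow addition at high dilution and helped by the Z-C4=C5 bond and the quaternary C10 that pre-bend the chain; and aldehyde over lactone chemoselectivity, which is inherent to organochromium(III) reagents.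

Step 20
Reactants: 28 (8S)-alcohol; 29 isobutyric acid
Product: 30 (3aR,4R,6S,9S,10Z,11aR)-9-[(tert-butyldimethylsilyl)oxy]-6-hydroxy-6,10-dimethyl-3-methylidene-2-oxo-2,3,3a,4,5,6,7,8,9,11a-decahydrocyclodeca[b]furan-4-yl 2-methylpropanoate
Conditions: PPh3, DIAD, toluene, 0 °C to rt
Reagents that add atoms: none
Why: Mitsunobu esterification; SN2 displacement of the C8 oxyphosphonium by isobutyrate inverts C8 from S to R and installs the ester in one step, while the tertiary C10–OH cannot be activated.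

Step 21
Reactants: 30 TBS ether of the target
Product: 31 (3aR,4R,6S,9S,10Z,11aR)-6,9-dihydroxy-6,10-dimethyl-3-methylidene-2-oxo-2,3,3a,4,5,6,7,8,9,11a-decahydrocyclodeca[b]furan-4-yl 2-methylpropanoate (CNP0163972.1)
Conditions: HF·pyridine, pyridine, THF, 0 °C to rt
Reagents that add atoms: none
Why: fluoride-mediated desilylation of the allylic TBS ether under buffered conditions that leave the α-methylene lactone and the isobutyrate intact.

## Compound list

1 | 2-(bromomethyl)acrylic acid | C=C(CBr)C(=O)O | starting material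
2 | 4-methoxybenzyl alcohol | COc1ccc(CO)cc1 | starting material
3 | 2-{[(4-methoxybenzyl)oxy]methyl}acrylic acid | C=C(COCc1ccc(OC)cc1)C(=O)O | intermediate
4 | (E)-crotonaldehyde | C/C=C/C=O | starting material
5 | 1-propynylmagnesium bromide | CC#C[Mg]Br | starting material
6 | rac-(E)-hept-2-en-5-yn-4-ol | C/C=C/C(O)C#CC | intermediate
7 | (4S,2E)-hept-2-en-5-yn-4-ol | C/C=C/[C@H](O)C#CC | intermediate
8 | sodium cyclic vinylalanate (five-membered O–Al–C=C ring, bis(2-methoxyethoxy)aluminate) | C/C=C/[C@@H]1O[Al-](OCCOC)(OCCOC)C(C)=C1.[Na+] | intermediate (not isolated)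
9 | (2E,4S,5Z)-6-iodohepta-2,5-dien-4-ol | C/C=C/[C@H](O)/C=C(/C)I | intermediate
10 | (2E,4S,5Z)-6-iodohepta-2,5-dien-4-yl 2-{[(4-methoxybenzyl)oxy]methyl}acrylate | C/C=C/[C@H](OC(=O)C(=C)COCc1ccc(OC)cc1)/C=C(/C)I | intermediate
11 | (5S)-5-[(1Z)-2-iodoprop-1-en-1-yl]-3-{[(4-methoxybenzyl)oxy]methyl}furan-2(5H)-one | O=C1O[C@H](/C=C(/C)I)C=C1COCc2ccc(OC)cc2 | intermediate
12 | geraniol | CC(C)=CCC/C(C)=C/CO | starting material
13 | (2S,3S)-2,3-epoxygeraniol | CC(C)=CCC[C@]1(C)O[C@H]1CO | intermediate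
14 | (3S)-3,7-dimethyloct-6-ene-1,3-diol | CC(C)=CCC[C@](C)(O)CCO | intermediate
15 | (4S)-2,2,4-trimethyl-4-(4-methylpent-3-en-1-yl)-1,3-dioxane | CC(C)=CCC[C@@]1(C)CCOC(C)(C)O1 | intermediate
16 | secondary ozonide (3,3-dimethyl-1,2,4-trioxolane carrying the dioxanylethyl chain at C5) | CC1(C)OOC(CC[C@@]2(C)CCOC(C)(C)O2)O1 | intermediate (not isolated)
17 | 3-[(4S)-2,2,4-trimethyl-1,3-dioxan-4-yl]propanal | O=CCC[C@@]1(C)CCOC(C)(C)O1 | intermediate
18 | alkenylchromium(III) dichloride from 11 (Cr in place of I, Z retained) | O=C1O[C@H](/C=C(/C)[Cr](Cl)Cl)C=C1COCc2ccc(OC)cc2 | intermediate (not isolated)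
19 | (5R)-5-{(1Z)-3-hydroxy-2-methyl-5-[(4S)-2,2,4-trimethyl-1,3-dioxan-4-yl]pent-1-en-1-yl}-3-{[(4-methoxybenzyl)oxy]methyl}furan-2(5H)-one, C3 epimers | O=C1O[C@H](/C=C(/C)C(O)CC[C@@]2(C)CCOC(C)(C)O2)C=C1COCc3ccc(OC)cc3 | intermediate
20 | (5R)-5-{(1Z)-2-methyl-3-oxo-5-[(4S)-2,2,4-trimethyl-1,3-dioxan-4-yl]pent-1-en-1-yl}-3-{[(4-methoxybenzyl)oxy]methyl}furan-2(5H)-one | O=C1O[C@H](/C=C(/C)C(=O)CC[C@@]2(C)CCOC(C)(C)O2)C=C1COCc3ccc(OC)cc3 | intermediate
21 | (5R)-5-{(1Z,3S)-3-hydroxy-2-methyl-5-[(4S)-2,2,4-trimethyl-1,3-dioxan-4-yl]pent-1-en-1-yl}-3-{[(4-methoxybenzyl)oxy]methyl}furan-2(5H)-one | O=C1O[C@H](/C=C(/C)[C@@H](O)CC[C@@]2(C)CCOC(C)(C)O2)C=C1COCc3ccc(OC)cc3 | intermediate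
22 | (5R)-5-{(1Z,3S)-3-[(tert-butyldimethylsilyl)oxy]-2-methyl-5-[(4S)-2,2,4-trimethyl-1,3-dioxan-4-yl]pent-1-en-1-yl}-3-{[(4-methoxybenzyl)oxy]methyl}furan-2(5H)-one | O=C1O[C@H](/C=C(/C)[C@@H](O[Si](C)(C)C(C)(C)C)CC[C@@]2(C)CCOC(C)(C)O2)C=C1COCc3ccc(OC)cc3 | intermediate
23 | (5R)-5-{(1Z,3S)-3-[(tert-butyldimethylsilyl)oxy]-2-methyl-5-[(4S)-2,2,4-trimethyl-1,3-dioxan-4-yl]pent-1-en-1-yl}-3-(hydroxymethyl)furan-2(5H)-one | O=C1O[C@H](/C=C(/C)[C@@H](O[Si](C)(C)C(C)(C)C)CC[C@@]2(C)CCOC(C)(C)O2)C=C1CO | intermediate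
24 | (5R)-3-(bromomethyl)-5-{(1Z,3S)-3-[(tert-butyldimethylsilyl)oxy]-2-methyl-5-[(4S)-2,2,4-trimethyl-1,3-dioxan-4-yl]pent-1-en-1-yl}furan-2(5H)-one | O=C1O[C@H](/C=C(/C)[C@@H](O[Si](C)(C)C(C)(C)C)CC[C@@]2(C)CCOC(C)(C)O2)C=C1CBr | intermediate
25 | (5R)-3-(bromomethyl)-5-[(1Z,3S,6S)-3-[(tert-butyldimethylsilyl)oxy]-6,8-dihydroxy-2,6-dimethyloct-1-en-1-yl]furan-2(5H)-one | O=C1O[C@H](/C=C(/C)[C@@H](O[Si](C)(C)C(C)(C)C)CC[C@](C)(O)CCO)C=C1CBr | intermediate
26 | (5R)-3-(bromomethyl)-5-[(1Z,3S,6S)-3-[(tert-butyldimethylsilyl)oxy]-6-hydroxy-2,6-dimethyl-8-oxooct-1-en-1-yl]furan-2(5H)-one | O=C1O[C@H](/C=C(/C)[C@@H](O[Si](C)(C)C(C)(C)C)CC[C@](C)(O)CC=O)C=C1CBr | intermediate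
27 | allylchromium(III) dichloride from 26 (CrCl2 on C13 in place of Br) | O=C1O[C@H](/C=C(/C)[C@@H](O[Si](C)(C)C(C)(C)C)CC[C@](C)(O)CC=O)C=C1C[Cr](Cl)Cl | intermediate (not isolated)
28 | (3aR,4S,6S,9S,10Z,11aR)-9-[(tert-butyldimethylsilyl)oxy]-4,6-dihydroxy-6,10-dimethyl-3-methylidene-3a,4,5,6,7,8,9,11a-octahydrocyclodeca[b]furan-2(3H)-one | C=C1C(=O)O[C@@H]2/C=C(/C)[C@@H](O[Si](C)(C)C(C)(C)C)CC[C@](C)(O)C[C@H](O)[C@@H]12 | intermediate
29 | isobutyric acid | CC(C)C(=O)O | starting material
30 | (3aR,4R,6S,9S,10Z,11aR)-9-[(tert-butyldimethylsilyl)oxy]-6-hydroxy-6,10-dimethyl-3-methylidene-2-oxo-2,3,3a,4,5,6,7,8,9,11a-decahydrocyclodeca[b]furan-4-yl 2-methylpropanoate | C=C1C(=O)O[C@@H]2/C=C(/C)[C@@H](O[Si](C)(C)C(C)(C)C)CC[C@](C)(O)C[C@@H](OC(=O)C(C)C)[C@@H]12 | intermediate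
31 | (3aR,4R,6S,9S,10Z,11aR)-6,9-dihydroxy-6,10-dimethyl-3-methylidene-2-oxo-2,3,3a,4,5,6,7,8,9,11a-decahydrocyclodeca[b]furan-4-yl 2-methylpropanoate | C=C1C(=O)O[C@@H]2/C=C(/C)[C@@H](O)CC[C@](C)(O)C[C@@H](OC(=O)C(C)C)[C@@H]12 | target

## Count and risks

Total step count: 21. Longest linear sequence: 16 steps (crotonaldehyde: steps 2–6, then 11–21).

**Most likely to fail, first: step 19 (macrocyclisation).** Intermolecular coupling could outrun closure of the medium ring. The free C10–OH could protonate the allylchromium species, which would give simple reduction of the C–Br bond. The β-hydroxy aldehyde could dehydrate on the Lewis-acidic chromium salts. Facial or simple diastereoselection could also be lower than the chair model predicts. The fallback replaces the reductive chromium chemistry by a preformed allylboron nucleophile and sets out from bromide 24. Palladium-catalysed borylation (Pd(dba)2 cat., bis(pinacolato)diboron, DMSO, 50 °C) should give the allylboronate acetonide F1. Acetonide hydrolysis (AcOH/THF/H2O) should give the diol allylboronate F2, and Dess–Martin oxidation the aldehyde allylboronate F3. Heating F3 in toluene at high dilution (or with catalytic Sc(OTf)3) should close the ring by a type-I intramolecular allylboration through the same closed chair arrangement. Hydrolysis of the borate brings the route back at 28.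

**Second: step 20 (Mitsunobu at C8).** Backside attack on the hindered C8 oxyphosphonium may be slow. Elimination toward C8=C9 or toward the conjugated C7=C8 diene may then take over, or acylation may occur with retention. The fallback inverts C8 by redox and sets out from 28. Dess–Martin oxidation should give the C8 ketone F4. Luche reduction (NaBH4, CeCl3·7H2O, MeOH, −78 °C), with hydride approaching C8 anti to the neighbouring C7–C11 bond, should give the (8R)-alcohol F5. Acylation with isobutyric anhydride/DMAP brings the route back at 30.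

**Third: step 13 (CBS reduction).** Facial discrimination on the Z-enone may be poor, conjugate reduction by the borane may compete, or the γ-acyloxy Z-enone may isomerise (Z to E, or by enolisation through C6–H) during steps 12 and 13. The fallback sets C3 during C–C bond formation and sets out from 11 and 17. An asymmetric Nozaki–Hiyama–Kishi coupling (CrCl2/NiCl2 with a chiral sulfonamide ligand and base) should deliver the (3S)-alcohol directly. It comes back at 21, so the ketone 20 is never made; no new compound is needed.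

## Further compounds

F1 | step 19 | (5R)-5-{(1Z,3S)-3-[(tert-butyldimethylsilyl)oxy]-2-methyl-5-[(4S)-2,2,4-trimethyl-1,3-dioxan-4-yl]pent-1-en-1-yl}-3-[(4,4,5,5-tetramethyl-1,3,2-dioxaborolan-2-yl)methyl]furan-2(5H)-one | O=C1O[C@H](/C=C(/C)[C@@H](O[Si](C)(C)C(C)(C)C)CC[C@@]2(C)CCOC(C)(C)O2)C=C1CB3OC(C)(C)C(C)(C)O3
F2 | step 19 | (5R)-5-[(1Z,3S,6S)-3-[(tert-butyldimethylsilyl)oxy]-6,8-dihydroxy-2,6-dimethyloct-1-en-1-yl]-3-[(4,4,5,5-tetramethyl-1,3,2-dioxaborolan-2-yl)methyl]furan-2(5H)-one | O=C1O[C@H](/C=C(/C)[C@@H](O[Si](C)(C)C(C)(C)C)CC[C@](C)(O)CCO)C=C1CB2OC(C)(C)C(C)(C)O2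
F3 | step 19 | (5R)-5-[(1Z,3S,6S)-3-[(tert-butyldimethylsilyl)oxy]-6-hydroxy-2,6-dimethyl-8-oxooct-1-en-1-yl]-3-[(4,4,5,5-tetramethyl-1,3,2-dioxaborolan-2-yl)methyl]furan-2(5H)-one | O=C1O[C@H](/C=C(/C)[C@@H](O[Si](C)(C)C(C)(C)C)CC[C@](C)(O)CC=O)C=C1CB2OC(C)(C)C(C)(C)O2
F4 | step 20 | (3aS,6S,9S,10Z,11aR)-9-[(tert-butyldimethylsilyl)oxy]-6-hydroxy-6,10-dimethyl-3-methylidene-3a,5,6,7,8,9-hexahydrocyclodeca[b]furan-2,4(3H,11aH)-dione (28 with C8=O) | C=C1C(=O)O[C@@H]2/C=C(/C)[C@@H](O[Si](C)(C)C(C)(C)C)CC[C@](C)(O)CC(=O)[C@@H]12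
F5 | step 20 | (3aR,4R,6S,9S,10Z,11aR)-9-[(tert-butyldimethylsilyl)oxy]-4,6-dihydroxy-6,10-dimethyl-3-methylidene-3a,4,5,6,7,8,9,11a-octahydrocyclodeca[b]furan-2(3H)-one (C8 epimer of 28) | C=C1C(=O)O[C@@H]2/C=C(/C)[C@@H](O[Si](C)(C)C(C)(C)C)CC[C@](C)(O)C[C@@H](O)[C@@H]12
F0 | step 13 | none | none
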